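## The problem

1. Compound 23 is a cyclohexane in which all six ring carbons carry oxygen: acetates at C1 and C6, free hydroxyls at C2 and C3, an oxirane bridging C4 and the fully substituted C5, and on C5 the exocyclic C7H2 benzoate. These locants are used for every intermediate, ring or chain; β is the ring face of O1, α the other.
2. Six contiguous stereocentres must be set in one absolute series: O1 β, O2 α, O3 β, oxirane oxygen α, C7 β, O6 α.
3. O6, O1 and O2 are mutually trans, the pattern of C2 to C4 of D-glucose. These three centres can therefore be bought and made to direct the rest: O6 can steer the creation of C5 by chelation, and O2 together with O5 defines the face from which C3 and C4 are oxidised.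
4. The six oxygens finish in four different states (acetate, free hydroxyl, benzoate, oxirane), which calls for a planned order of unmasking and not for late selective acylation.
5. The sensitive parts are the oxirane (acid, nucleophiles), the 3-hydroxyl trans to it (Payne migration in base) and the C1 acetate beside a free hydroxyl (acyl migration in base), so the last operations have to be neutral.
6. The feature that opens the ring disconnection is the pair C3/C4. The oxirane oxygen is O5 bound to C4 on the α face, the result of O5 displacing a β leaving group on C4. A C3,C4 β-cis-diol is what an alkene C3=C4 gives when it is osmylated anti to its two allylic oxygens O2 and O5.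
7. The carbocycle thus hides an unsubstituted ring alkene C3=C4 between C2 and the C5 carbinol, which is the retron of a ring-closing metathesis of two vinyl groups on a C5–C6–C1–C2 chain.

## Retrosynthesis

**Final unmasking (23 from 22).** Only the benzyl–O2 bond is cut. A benzyl ether on O2 is preferred to an acyl or silyl group because its removal by hydrogenolysis is neutral, so neither acetyl migration from O1 nor Payne migration of the oxirane can start. Compound 22 already has both acetates, the benzoate and the oxirane in place. The forward step only has to spare an oxirane that has no benzylic or allylic C–O bond.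

**Oxirane (22 from 20, 20 from 18, 18 from 17).** The C4–O5 bond is cut, then the C3–O and C4–O bonds.
- Closing O5 onto C4 of the cyclic sulfate 20 fixes the regiochemistry, because only C4 can be reached in a three-membered transition state, and C3 stays masked as a non-nucleophilic sulfate monoester.
- A direct epoxidation of 17 is no substitute: it would place the oxirane on C3–C4, and the hydroxyl-directed (α) epoxide is syn to O5 and cannot migrate to C4–C5.
- Triol 18 follows from cyclohexene 17 by one dihydroxylation, which must occur on the β face.

**Acyl pattern (17 from 15, 15 from 14).** The two 4-methoxybenzyl (PMB) ethers on O1 and O6 are exchanged for acetates. This is done on the alkene, before any oxidation, for two reasons: the anisyl rings do not survive the ruthenium oxidant of the sulfate step, and after oxirane formation the 3-hydroxyl would be acetylated as well. The forward steps ask only that the tertiary 5-hydroxyl stays unacylated.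

**Carbocycle (14 from 13).** The C3=C4 double bond is cut to two vinyl groups. Against the neighbouring cuts (C4–C5 by aldol-type closure, C5–C6 or C1–C2) this one creates no stereocentre and tolerates every group present. It leaves an acyclic diene 13 whose four stereocentres are a sugar triad plus one centre set under acyclic control. The forward reaction must favour cyclisation over oligomerisation.

**C5–C7 bond (13 from 11; 11 from 8 and 9 by way of 10).** The benzoate comes from the primary hydroxyl of diol 11, where the only competitor is a tertiary alcohol. Diol 11 is cut at C5–C7 to vinyl ketone 8 and a hydroxymethyl anion equivalent made from silane 9. Adding C7 to the vinyl ketone, not a vinyl group to a C7-bearing ketone, is dictated by stereochemistry: under chelation by O6 the incoming group ends up trans to O6 on the future ring, so the C5 hydroxyl ends up cis to O6 as required. A silicon-masked hydroxymethyl is preferred to an alkoxymethyl nucleophile because it frees O7 at once, so the benzoate is installed before the ring exists and no acylation has to be done at the end among three hydroxyls. The forward step needs 1,2-addition and chelation control.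

**C4–C5 bond (8 from 7; 7 from 5 and 6).** The ketone is cut to enal 5 and vinylmagnesium bromide 6, through alcohol 7 whose new centre is lost on oxidation. This is two routine operations and no selectivity problem.

**Chain from the pyranoside (5 from 4, 4 from 3, 3 from 2, 2 from 1).** The enal is the zinc fragmentation product of 6-iodo glycoside 4: the C5–O5 ring bond and the C6–I bond are cut, C1 becoming the aldehyde (future C5) and C5=C6 the second vinyl group (future C3).
- The acetal of 1 separates O4/O6 from O2/O3 at the outset: O2 and O3 (future O6, O1) receive PMB, and regioselective reductive opening leaves benzyl on O4 (future O2) and frees O6 for iodination.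
- The only demand is the regiochemistry of the acetal opening.

## Roads not taken

**Alternative 1:** Enantioselective desymmetrisation of an achiral para-quinol.
- Cut and key step: the C6–O bond is made by oxa-Michael addition. Quinol A1 (a cyclohexadienone that already carries O5 and the C7 benzoate) condenses through its hydroxyl with 2-methylpropanal A2 under a chiral binaphthol-derived phosphoric acid, and the hemiacetal adds to one enantiotopic enone carbon to give the cis-fused dioxolane enone A3.
- Merits: A1 is two steps from a simple phenol, chirality is catalytic, and one step sets C5 and C6 with the required cis relation. On length to the first chiral ring and on independence from the chiral pool this road is better than the chosen one.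
- Weak points for 23: A3 holds only two of the six centres. C1 is a bare methylene and C2 a ketone, so O1 must be introduced by enolate oxidation and O2 by reduction, each with its own facial problem. The C3=C4 enone still needs the anti-dihydroxylation and oxirane chemistry of the chosen plan. The acetal ties O5 to O6, the two oxygens that must end differently, and has to be cleaved by acid in the presence of a β-oxygenated ketone or the oxirane.
- Comparison: the chosen plan sets against the shorter start three centres of guaranteed configuration, an oxygen on C1 from the first compound, and a single selectivity-determining step after ring formation.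

**Alternative 2:** Enzymatic aldol coupling followed by spontaneous nitroaldol closure.
- Cut and key step: C6–C1 and C4–C5 are cut. L-Rhamnulose-1-phosphate aldolase joins dihydroxyacetone phosphate A4 to the nitro aldehyde A5, and the nitronate carbon then adds to the ketone to give nitrocyclitol phosphate A6.
- Merits: one pot in water closes the carbocycle with every ring carbon functionalised, the tertiary carbinol and C7 included, without protecting groups. In step economy to the carbon skeleton it is clearly superior.
- Weak points for 23:
  - C4 carries nitrogen on the α face where the target needs O5 to displace a β oxygen leaving group. Converting the nitro group (to a ketone, then reduction and activation) adds several redox steps through an epimerisable α-hydroxy ketone.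
  - The five free hydroxyls and the phosphate of A6 have no built-in differentiation, while 23 needs two acetates, two free hydroxyls and a benzoate.
  - The configurations rest on the enzyme's facial preference and on the reversibility of the nitroaldol step, so A6 is an expected isomer and not a controlled one.
  - A5 itself needs a synthesis.
- Comparison: the chosen plan is longer to the ring but differentiates the oxygens from the first step and has oxygen at every position.

**Alternative 3:** Ferrier carbocyclisation of a glucose-derived enol ether.
- Cut and key step: the C4–C5 bond is cut. The 6-deoxy-hex-5-enopyranoside A7 is hydroxymercurated by Hg(OCOCF3)2 A8 (divalent mercury), the hemiacetal opens, and the mercurated carbon adds to the aldehyde to give hydroxy cyclohexanone A9.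
- Merits: the closure is reliable and uses the sugar triad for C3, C2 and C1, so O3 comes from the sugar. After elimination to the C4=C5 enone, C7 can be attached by a Morita–Baylis–Hillman hydroxymethylation, C6 set by 1,2-reduction, and the oxirane made in one hydroxyl-directed epoxidation syn to O6. That endgame is shorter than the dihydroxylation and sulfate sequence, and here this road is at least as good as the chosen one.
- Weak points for 23: in A9, C5 is a methylene and C7 is absent. The quaternary centre must be built on a polyalkoxy cyclohexenone that readily loses its β-alkoxy groups towards aromatisation under the amine or phosphine catalysis of the hydroxymethylation. The C6 reduction and the epoxidation both depend on substrate control in the ring. A mercury salt is needed.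
- Comparison: overall length is similar. The chosen plan sets against the shorter endgame a C5 centre fixed by chelation in the acyclic series, where elimination is not driven by aromatisation, a metal-light ring closure that touches no stereocentre, and no mercury.

Key step: step 9

Remark: the PMB ether on O6 is taken to chelate magnesium as well as a benzyl ether does; the stereochemical argument of step 7 rests on this. Compound 1 is purchased.

## Route

Step 1
Reactants: 1 methyl 4,6-O-benzylidene-α-D-glucopyranoside
Product: 2 2,3-di-O-PMB ether of 1
Conditions: NaH, PMBCl, Bu4NI (cat.), DMF, 0 °C → rt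
Reagents that add atoms: 4-methoxybenzyl chloride, COc1ccc(CCl)cc1
Why: Williamson etherification of the two free hydroxyls; the acetal is stable to base and no stereocentre is touched.

Step 2
Reactants: 2 2,3-di-O-PMB benzylidene glucoside
Product: 3 methyl 4-O-benzyl-2,3-di-O-PMB-α-D-glucopyranoside (6-OH free)
Conditions: BH3·THF, Cu(OTf)2 (cat.), CH2Cl2, 0 °C → rt; MeOH quench
Reagents that add atoms: none
Why: Regioselective reductive opening of a 4,6-O-benzylidene acetal: activation at the more accessible O6, reduction of the oxocarbenium ion by borane, benzyl retained on O4; the catalytic Lewis acid should be mild enough to spare the PMB ethers.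

Step 3
Reactants: 3 6-hydroxy glucoside
Product: 4 methyl 4-O-benzyl-6-deoxy-6-iodo-2,3-di-O-PMB-α-D-glucopyranoside
Conditions: I2, PPh3, imidazole, toluene, 70 °C
Reagents that add atoms: iodine, II
Why: Garegg–Samuelsson iodination; SN2 displacement of the primary alkoxyphosphonium ion, all secondary oxygens being etherified.

Step 4
Reactants: 4 6-iodo glucoside
Product: 5 (2R,3S,4R)-4-(benzyloxy)-2,3-bis(PMB-oxy)hex-5-enal
Conditions: Zn dust (activated), THF/H2O 9:1, sonication, 40 °C
Reagents that add atoms: none
Why: Bernet–Vasella reductive fragmentation: Zn inserts into C–I, the organozinc expels the ring oxygen across C5–O5 and the hemiacetal collapses to the aldehyde; the three ether centres are untouched and the enal is used at once to avoid α-epimerisation.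

Step 5
Reactants: 5 hex-5-enal; 6 vinylmagnesium bromide
Product: 7 octa-1,7-dien-3-ol (both carbinol epimers)
Conditions: THF, −78 → 0 °C; aq. NH4Cl
Reagents that add atoms: none
Why: Grignard 1,2-addition to the aldehyde; the new carbinol centre is removed in step 6, so both epimers are carried on.

Step 6
Reactants: 7 dienol
Product: 8 (4R,5S,6R)-6-(benzyloxy)-4,5-bis(PMB-oxy)octa-1,7-dien-3-one
Conditions: Dess–Martin periodinane, CH2Cl2, 0 °C → rt
Reagents that add atoms: none
Why: Dess–Martin oxidation of a secondary allylic alcohol under near-neutral conditions, which avoids β-elimination of the O1 ether and epimerisation at C6; the vinyl ketone is used immediately.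

Step 7
Reactants: 8 vinyl ketone; 9 (chloromethyl)(isopropoxy)dimethylsilane
Product: 11 C5,C7-diol diene, via silylmethyl carbinol 10 (not isolated)
Conditions: 9, Mg, THF, reflux (gives (iPrO)Me2SiCH2MgCl); 8, THF, −78 → −20 °C; aq. NH4Cl; crude 10, KF, KHCO3, 30 % H2O2, THF/MeOH, rt
Reagents that add atoms: hydrogen peroxide, OO
Why: Tamao nucleophilic hydroxymethylation: the silylmethyl Grignard reagent adds 1,2 to the ketone held in a five-membered Cram chelate (Mg between the carbonyl oxygen and the O6 ether) from the face of the C6 hydrogen, so the C5 hydroxyl becomes cis to O6 on the future ring; Tamao oxidation then converts C–Si into C–OH without touching the new centre.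

Step 8
Reactants: 11 C5,C7-diol diene; 12 benzoyl chloride
Product: 13 [(2R,3R,4S,5R)-5-(benzyloxy)-2-ethenyl-2-hydroxy-3,4-bis(PMB-oxy)hept-6-en-1-yl] benzoate
Conditions: pyridine, CH2Cl2, 0 °C
Reagents that add atoms: none
Why: Selective acylation of the primary hydroxyl; the tertiary allylic hydroxyl is too hindered to react under these conditions.

Step 9
Reactants: 13 diene benzoate
Product: 14 [(1R,4R,5S,6R)-4-(benzyloxy)-1-hydroxy-5,6-bis(PMB-oxy)cyclohex-2-en-1-yl]methyl benzoate
Conditions: second-generation Grubbs catalyst RuCl2(=CHPh)(PCy3)(H2IMes) (5 mol %), CH2Cl2 (5 mM), 40 °C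
Reagents that add atoms: none
Why: Olefin metathesis by the Chauvin mechanism: the ruthenium benzylidene first exchanges with the less hindered C3 vinyl group, the resulting alkylidene adds across the C4 vinyl group in a [2+2] step, and cycloreversion of the ruthenacyclobutane releases the ring alkene and a ruthenium methylidene that carries the chain, ethene leaving the solution. The closest known reaction type is the ring-closing metathesis of carbohydrate-derived octa-1,7-dienes to conduritol-type cyclohexenes. The single ring is closed as a six-membered carbocycle by formation of C3=C4 alone, and the ring size allows only the cis alkene. No stereocentre is formed; C5, C6, C1 and C2 lie outside the reacting carbons and the neutral conditions cannot epimerise them. The selectivity required is cyclisation over intermolecular metathesis, which high dilution, the four substituted sp3 carbons of the tether and the irreversible loss of ethene should secure. The free tertiary allylic hydroxyl is tolerated by this catalyst and, having no carbinol hydrogen, cannot be isomerised to a ketone by ruthenium hydride by-products; the benzoate and the ethers are inert.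

Step 10
Reactants: 14 cyclohexene bis-PMB ether
Product: 15 cyclohex-3-ene-1β,5α,6α-triol (2α-OBn, 5β-CH2OBz)
Conditions: DDQ, CH2Cl2/pH 7 buffer 10:1, 0 °C → rt
Reagents that add atoms: none
Why: Oxidative cleavage of both PMB ethers (hydride abstraction to the anisyl-stabilised oxocarbenium ion, then hydrolysis); the benzyl ether, benzoate and alkene are inert, and the aqueous buffer is there to intercept the cation before the neighbouring 5-hydroxyl can form an anisylidene acetal.

Step 11
Reactants: 15 triol; 16 acetic anhydride
Product: 17 1β,6α-diacetate (5α-OH free)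
Conditions: pyridine, DMAP (cat.), CH2Cl2, 0 °C
Reagents that add atoms: none
Why: Acetylation of the two secondary hydroxyls; the tertiary hydroxyl should not acylate at 0 °C, and placing the acetates now keeps anisyl groups out of the later ruthenium oxidation.

Step 12
Reactants: 17 cyclohexene diacetate
Product: 18 3β,4β,5α-triol
Conditions: OsO4 (cat.), NMO, acetone/H2O 4:1, rt
Reagents that add atoms: osmium tetroxide, O=[Os](=O)(=O)=O; N-methylmorpholine N-oxide, C[N+]1([O-])CCOCC1; water, O
Why: Upjohn syn-dihydroxylation; by Kishi's rule OsO4 adds anti to both allylic oxygens, here the β face, because the O2 ether and the pseudoaxial 5-hydroxyl occupy the α face of the half-chair; this sets C3 and C4.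

Step 13
Reactants: 18 triol
Product: 20 3β,4β-cyclic sulfate, via cyclic sulfite 19 (not isolated)
Conditions: SOCl2, Et3N, CH2Cl2, 0 °C; then RuCl3·xH2O (cat.), NaIO4, MeCN/H2O, 0 °C
Reagents that add atoms: thionyl chloride, O=S(Cl)Cl; sodium periodate, [Na+].[O-]I(=O)(=O)=O
Why: Gao–Sharpless cyclic sulfate synthesis: the cis-3,4-diol closes to the five-membered sulfite much faster than the hindered tertiary hydroxyl (trans to O4) reacts, and RuO4 formed in situ oxidises sulfur within minutes, before the single benzyl ether is attacked.

Step 14
Reactants: 20 cyclic sulfate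
Product: 22 4α,5α-epoxy-3β-ol, via epoxy sulfate sodium salt 21 (not isolated)
Conditions: NaH, THF, 0 °C; then H2SO4 (cat.), H2O, THF, rt
Reagents that add atoms: none
Why: Payne-type closure of a β-hydroxy cyclic sulfate: the C5 alkoxide lies anti to the C4–O bond and displaces it in a 3-exo-tet SN2 step with inversion at C4, giving the α-oxirane; C3 remains a non-nucleophilic sulfate monoester, which is then hydrolysed at sulfur by catalytic acid with retention at C3.

Step 15
Reactants: 22 O2-benzyl epoxy alcohol
Product: 23 [(1S,2R,3S,4R,5R,6S)-2,3-diacetoxy-4,5-dihydroxy-7-oxabicyclo[4.1.0]heptan-1-yl]methyl benzoate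
Conditions: H2 (1 atm), Pd/C (10 %), EtOAc, rt
Reagents that add atoms: none
Why: Hydrogenolysis of the one benzyl ether under neutral conditions in a non-nucleophilic solvent; the oxirane has no benzylic or allylic C–O bond, and without base neither acetyl migration nor Payne rearrangement can occur.

## Compound list

1 | methyl 4,6-O-[(R)-benzylidene]-α-D-glucopyranoside | CO[C@H]1O[C@@H]2CO[C@@H](c3ccccc3)O[C@H]2[C@H](O)[C@H]1O | starting material
2 | methyl 4,6-O-[(R)-benzylidene]-2,3-di-O-(4-methoxybenzyl)-α-D-glucopyranoside | CO[C@H]1O[C@@H]2CO[C@@H](c3ccccc3)O[C@H]2[C@H](OCc2ccc(OC)cc2)[C@H]1OCc1ccc(OC)cc1 | intermediate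
3 | methyl 4-O-benzyl-2,3-di-O-(4-methoxybenzyl)-α-D-glucopyranoside | CO[C@H]1O[C@H](CO)[C@@H](OCc2ccccc2)[C@H](OCc2ccc(OC)cc2)[C@H]1OCc1ccc(OC)cc1 | intermediate
4 | methyl 4-O-benzyl-6-deoxy-6-iodo-2,3-di-O-(4-methoxybenzyl)-α-D-glucopyranoside | CO[C@H]1O[C@H](CI)[C@@H](OCc2ccccc2)[C@H](OCc2ccc(OC)cc2)[C@H]1OCc1ccc(OC)cc1 | intermediate
5 | (2R,3S,4R)-4-(benzyloxy)-2,3-bis[(4-methoxybenzyl)oxy]hex-5-enal (aldehyde carbon = future C5, vinyl CH = future C3) | O=C[C@H](OCc1ccc(OC)cc1)[C@@H](OCc1ccc(OC)cc1)[C@H](OCc1ccccc1)C=C | intermediate
6 | vinylmagnesium bromide | C=C[Mg]Br | starting material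
7 | 6-(benzyloxy)-4,5-bis[(4-methoxybenzyl)oxy]octa-1,7-dien-3-ol, both carbinol epimers, ether carbons as in 5 | C=CC(O)[C@H](OCc1ccc(OC)cc1)[C@@H](OCc1ccc(OC)cc1)[C@H](OCc1ccccc1)C=C | intermediate
8 | (4R,5S,6R)-6-(benzyloxy)-4,5-bis[(4-methoxybenzyl)oxy]octa-1,7-dien-3-one | C=CC(=O)[C@H](OCc1ccc(OC)cc1)[C@@H](OCc1ccc(OC)cc1)[C@H](OCc1ccccc1)C=C | intermediate
9 | (chloromethyl)(isopropoxy)dimethylsilane | CC(C)O[Si](C)(C)CCl | starting material
10 | silylmethyl carbinol: diol 11 with SiMe2(O-iPr) on C7 in place of the hydroxyl | C=C[C@@](O)(C[Si](C)(C)OC(C)C)[C@H](OCc1ccc(OC)cc1)[C@@H](OCc1ccc(OC)cc1)[C@H](OCc1ccccc1)C=C | intermediate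
11 | (2R,3R,4S,5R)-5-(benzyloxy)-2-ethenyl-3,4-bis[(4-methoxybenzyl)oxy]hept-6-ene-1,2-diol | C=C[C@@](O)(CO)[C@H](OCc1ccc(OC)cc1)[C@@H](OCc1ccc(OC)cc1)[C@H](OCc1ccccc1)C=C | intermediate
12 | benzoyl chloride | O=C(Cl)c1ccccc1 | starting material
13 | [(2R,3R,4S,5R)-5-(benzyloxy)-2-ethenyl-2-hydroxy-3,4-bis[(4-methoxybenzyl)oxy]hept-6-en-1-yl] benzoate | C=C[C@@](O)(COC(=O)c1ccccc1)[C@H](OCc1ccc(OC)cc1)[C@@H](OCc1ccc(OC)cc1)[C@H](OCc1ccccc1)C=C | intermediate
14 | [(1R,4R,5S,6R)-4-(benzyloxy)-1-hydroxy-5,6-bis[(4-methoxybenzyl)oxy]cyclohex-2-en-1-yl]methyl benzoate (target locants: 1β,6α-di-OPMB, 2α-OBn, 5α-OH, C7 β) | COc1ccc(CO[C@H]2[C@H](OCc3ccccc3)C=C[C@@](O)(COC(=O)c3ccccc3)[C@@H]2OCc2ccc(OC)cc2)cc1 | intermediate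
15 | 2α-(benzyloxy)-5β-[(benzoyloxy)methyl]cyclohex-3-ene-1β,5α,6α-triol (target locants) | O[C@H]1[C@H](OCc2ccccc2)C=C[C@@](O)(COC(=O)c2ccccc2)[C@@H]1O | intermediate
16 | acetic anhydride | CC(=O)OC(C)=O | starting material
17 | 1β,6α-diacetoxy-2α-(benzyloxy)-5β-[(benzoyloxy)methyl]cyclohex-3-en-5α-ol | CC(=O)O[C@H]1[C@H](OCc2ccccc2)C=C[C@@](O)(COC(=O)c2ccccc2)[C@@H]1OC(C)=O | intermediate
18 | 1β,6α-diacetoxy-2α-(benzyloxy)-5β-[(benzoyloxy)methyl]cyclohexane-3β,4β,5α-triol | CC(=O)O[C@H]1[C@H](OCc2ccccc2)[C@@H](O)[C@@H](O)[C@@](O)(COC(=O)c2ccccc2)[C@@H]1OC(C)=O | intermediate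
19 | 3β,4β-cyclic sulfite of 18 (both sulfur epimers) | CC(=O)O[C@H]1[C@H](OCc2ccccc2)[C@H]3OS(=O)O[C@H]3[C@@](O)(COC(=O)c2ccccc2)[C@@H]1OC(C)=O | intermediate
20 | 3β,4β-cyclic sulfate of 18 | CC(=O)O[C@H]1[C@H](OCc2ccccc2)[C@H]3OS(=O)(=O)O[C@H]3[C@@](O)(COC(=O)c2ccccc2)[C@@H]1OC(C)=O | intermediate
21 | sodium 3β-O-sulfate of 22 (4α,5α-oxirane closed) | CC(=O)O[C@H]1[C@H](OCc2ccccc2)[C@@H](OS(=O)(=O)[O-])[C@@H]2O[C@]2(COC(=O)c2ccccc2)[C@@H]1OC(C)=O.[Na+] | intermediate
22 | 1β,6α-diacetoxy-2α-(benzyloxy)-5β-[(benzoyloxy)methyl]-4α,5α-epoxycyclohexan-3β-ol | CC(=O)O[C@H]1[C@H](OCc2ccccc2)[C@@H](O)[C@@H]2O[C@]2(COC(=O)c2ccccc2)[C@@H]1OC(C)=O | intermediate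
23 | [(1S,2R,3S,4R,5R,6S)-2,3-diacetoxy-4,5-dihydroxy-7-oxabicyclo[4.1.0]heptan-1-yl]methyl benzoate | CC(=O)O[C@H]1[C@H](O)[C@@H](O)[C@@H]2O[C@]2(COC(=O)c2ccccc2)[C@@H]1OC(C)=O | target

## Step count and least certain steps

Total: 15 steps. Longest linear sequence: 15 steps (1 to 23); the route is fully linear.

**Step 9 (key step).** Ring closure may be slow because the C4 vinyl group sits on a fully substituted carbon and the adjacent hydroxyl can bind ruthenium; intermolecular metathesis or double-bond migration could then overtake cyclisation. The fallback sets out from diol 11. Acetalisation with 2,2-dimethoxypropane and PPTS should give the C5,C7-isopropylidene diene F1, in which the free hydroxyl is gone and the spiro-dioxolane adds a gem-disubstituent bias. Metathesis with the same catalyst should then give the spiro-acetonide cyclohexene F2. Aqueous AcOH should release the cyclohexene C5,C7-diol F3, and benzoylation of its primary hydroxyl (BzCl, pyridine) returns to the route at 14.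

**Step 7.** The vinyl ketone may suffer conjugate addition or base-induced polymerisation, and chelation control may be incomplete if THF competes for magnesium. The fallback sets out from enal 5 and replaces the vinyl ketone by an alkynyl ketone. Lithium (trimethylsilyl)acetylide should give the propargylic alcohol F4, and Dess–Martin oxidation the silyl ynone F5, which adds Grignard reagents at the carbonyl. The same silylmethyl Grignard reagent under chelation control should give the alkynyl silylmethyl carbinol F6. The KF/KHCO3/H2O2 oxidation, which also removes the alkynyl silyl group, should give the ethynyl diol F7. Semi-hydrogenation over Pd/CaCO3 poisoned with Pb(OAc)2 and quinoline comes back to the route at 11.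

**Step 12.** Facial discrimination may be insufficient because the C7 arm lies on the β face that the oxidant must use, and osmylation beside the quaternary carbon may be sluggish. The fallback sets out from 17. Silylation of the tertiary hydroxyl (TESOTf, 2,6-lutidine) should give the 5α-triethylsilyl ether F8, whose bulky pseudoaxial group shields the α face more strongly. Dihydroxylation under the same conditions should give the silylated 3β,4β-diol F9, and HF·pyridine returns to the route at 18.

**Step 14.** Acyl transfer from the C6 acetate or the C7 benzoate to the C5 alkoxide may compete with closure, and the oxirane may open during the acidic hydrolysis of the sulfate monoester. The fallback sets out from triol 18, bypasses 19 to 21, and comes back at 22 by Mitsunobu cyclodehydration (PPh3, DIAD, THF). Only an oxyphosphonium group on O4 has an anti oxygen (O5) available for closure, so the same α-oxirane should form under nearly neutral conditions without a sulfate; this passes through no compound outside the list (entry F0).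

## Further compounds

F1 | step 9 | C5,C7-O-isopropylidene acetal of diol 11 (acyclic diene) | C=C[C@@]1(COC(C)(C)O1)[C@H](OCc1ccc(OC)cc1)[C@@H](OCc1ccc(OC)cc1)[C@H](OCc1ccccc1)C=C
F2 | step 9 | spiro-acetonide cyclohexene (14 with O5 and O7 bridged by isopropylidene in place of OH and OBz) | COc1ccc(CO[C@H]2[C@H](OCc3ccccc3)C=C[C@@]3(COC(C)(C)O3)[C@@H]2OCc2ccc(OC)cc2)cc1
F3 | step 9 | cyclohexene C5,C7-diol (14 without the benzoyl group) | COc1ccc(CO[C@H]2[C@H](OCc3ccccc3)C=C[C@@](O)(CO)[C@@H]2OCc2ccc(OC)cc2)cc1
F4 | step 7 | 1-(trimethylsilyl)alkynyl carbinol from 5 (both carbinol epimers) | C[Si](C)(C)C#CC(O)[C@H](OCc1ccc(OC)cc1)[C@@H](OCc1ccc(OC)cc1)[C@H](OCc1ccccc1)C=C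
F5 | step 7 | trimethylsilyl ynone (alkynyl analogue of 8) | C[Si](C)(C)C#CC(=O)[C@H](OCc1ccc(OC)cc1)[C@@H](OCc1ccc(OC)cc1)[C@H](OCc1ccccc1)C=C
F6 | step 7 | alkynyl silylmethyl carbinol (alkynyl analogue of 10) | C[Si](C)(C)C#C[C@@](O)(C[Si](C)(C)OC(C)C)[C@H](OCc1ccc(OC)cc1)[C@@H](OCc1ccc(OC)cc1)[C@H](OCc1ccccc1)C=C
F7 | step 7 | ethynyl diol (11 with ethynyl in place of the C4 vinyl group) | C#C[C@@](O)(CO)[C@H](OCc1ccc(OC)cc1)[C@@H](OCc1ccc(OC)cc1)[C@H](OCc1ccccc1)C=C
F8 | step 12 | 5α-O-triethylsilyl ether of 17 | CC(=O)O[C@H]1[C@H](OCc2ccccc2)C=C[C@@](O[Si](CC)(CC)CC)(COC(=O)c2ccccc2)[C@@H]1OC(C)=O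
F9 | step 12 | 5α-O-triethylsilyl ether of triol 18 | CC(=O)O[C@H]1[C@H](OCc2ccccc2)[C@@H](O)[C@@H](O)[C@@](O[Si](CC)(CC)CC)(COC(=O)c2ccccc2)[C@@H]1OC(C)=O
F0 | step 14 | none | none
A1 | alternative 1 | 4-[(benzoyloxy)methyl]-4-hydroxycyclohexa-2,5-dien-1-one | O=C1C=CC(O)(COC(=O)c2ccccc2)C=C1
A2 | alternative 1 | 2-methylpropanal | CC(C)C=O
A3 | alternative 1 | cis-fused 2-isopropyl-1,3-dioxolane enone (acetal across O5 and O6, ketone at C2, methylene at C1) | C1C(=O)C=C[C@]2(COC(=O)c3ccccc3)O[C@@H](C(C)C)O[C@H]12
A4 | alternative 2 | dihydroxyacetone phosphate | O=C(CO)COP(O)(O)=O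
A5 | alternative 2 | (2R,3S)-2,3-dihydroxy-4-nitrobutanal | O=C[C@H](O)[C@@H](O)C[N+](=O)[O-]
A6 | alternative 2 | nitrocyclitol phosphate (4α-nitro, C5 carbinol bearing CH2OPO3H2) | O[C@H]1[C@H](O)[C@@H](O)[C@H]([N+](=O)[O-])[C@@](O)(COP(O)(O)=O)[C@@H]1O
A7 | alternative 3 | methyl 2,3-di-O-benzyl-6-deoxy-4-O-(4-methoxybenzyl)-α-D-xylo-hex-5-enopyranoside | CO[C@H]1OC(=C)[C@@H](OCc2ccc(OC)cc2)[C@H](OCc2ccccc2)[C@H]1OCc1ccccc1
A8 | alternative 3 | mercury bis(trifluoroacetate) | O=C(O[Hg]OC(=O)C(F)(F)F)C(F)(F)F
A9 | alternative 3 | 3,4-bis(benzyloxy)-5-hydroxy-2-[(4-methoxybenzyl)oxy]cyclohexanone (ketone at C6, methylene at C5, carbinol at C4) | COc1ccc(CO[C@H]2[C@H](OCc3ccccc3)[C@@H](OCc3ccccc3)[C@@H](O)CC2=O)cc1
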